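- 4 questions stand on this flask: what is in chains at the look, whether any option pays, and what violet and green bring.

common to all: free monomer 0.10 M

| flask | initiator | temperature | remark | time |
|---|---|---|---|---|
| birch | 0.5 mol% | 20 °C | the very flask that is asked about, followed so far |  |
| cedar | 1 mol% | 5 °C | run made earlier |  |
| flask | 0.5 mol% | 20 °C |  | 4.0 h |

| run | time / min | monomer in chains / % | free monomer / % |
|---|---|---|---|
| birch | 60.0 | 64.0 | 34.5 |
| birch | 120 | 65.3 | 34.4 |
| birch | 180 | 64.4 | 34.5 |
| birch | 240 | 64.8 | 32.8 |
| cedar | 4.00 | 41.8 | 58.4 |
| cedar | 12.0 | 72.4 | 27.2 |
| cedar | 25.0 | 85.4 | 14.6 |
| cedar | 40.0 | 89.9 | 10.5 |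

(standard deviation of a reading: 0.5 percentage points)

- monomer in chains, in percent of the free monomer first charged, at 4.0 h
- what to do for the largest gain in monomer in chains; "none" if nothing gains more than 2 percentage points (grey / violet / green / teal / none)
- monomer in chains present, with what was taken out counted in, in percent of the free monomer first charged, after violet
- monomer in chains present, with what was taken out counted in, in percent of the free monomer first charged, after green

- grey: change nothing and wait 80 min more
- violet: at 4.0 h take out 90% of the monomer in chains then present, then wait 80 min
- green: at 4.0 h add free monomer, 50.0% of the amount charged, then wait 80 min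
- teal: at 4.0 h raise the temperature by 15 K, then wait 80 min

- what is taken out of monomer in chains is counted as made
- the analysis behind the earlier runs scatters by 0.5 percentage points, standard deviation
- additions bring no volume worth counting

- We work with the fraction left and not with the fraction made. The birch readings of monomer in chains average 64.6%, and that is our answer for now.
- We define the dose as the natural logarithm of one over the fraction not in chains, which is the pseudo-first-order rate constant integrated over time. For birch it is 1.04.
- Between the first and last birch readings the dose creeps up, which gives a further dose of 0.00999 over the 80 min of waiting. That is a reading within the scatter, and we assume the stop is a stall and not a balance.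
- Grey: the further dose acts on what is not in chains, so it gains 0.35 percentage points, less than the 2 points margin.
- Violet: taking out chains leaves the fraction not in chains as it stands, so the gain is the same and the total is 64.9%.
- Green: the added monomer joins what the dose acts on, so it gains 0.85 points, and the total is 65.4%.
- Teal: the 15 K rise would have to multiply the further dose about 5.71-fold to reach the margin, and we expect less.
- The forecast says 64.6%, none, 64.6% and 64.6%, on the ground that “the birch plateau is a stalled reaction”. It takes the totals as flat, while ours keep the small creep, so they stand a little higher.
- The flask gives 64.5% and none. The gains are 0.0052 points for grey, 0.0052 points for violet, 0.013 points for green and 0.007 points for teal, with totals of 64.5% after violet and 64.6% after green.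

    free monomer → decomposition product (k = 4.58 × 10⁻⁶ /s, Ea = 104 kJ/mol)
    2 growing radical → dead chain (k = 5.30 × 10⁶ /M/s, Ea = 12.0 kJ/mol)
    free monomer + growing radical → monomer in chains + growing radical, rate k3*[growing radical]*[free monomer] (k = 5380 /M/s, Ea = 20.0 kJ/mol)
    initiator → 2 initiating radical (k = 0.0105 /s, Ea = 73.0 kJ/mol)
    free monomer + initiating radical → growing radical + monomer in chains (k = 2.51 × 10⁵ /M/s, Ea = 20.0 kJ/mol)
    (constants at 20 °C)

- The dose of the flask is 1.04, and its initiator stands at 0% at 240 min.
- The neighbouring flask is charged with 0.40 M of free monomer at the same loading, so its charged c(initiator) is 4.00 times as large. We take the dose to follow the square root of the charged c(initiator). That gives 2.08, and so 87.5% in chains. The neighbouring flask holds 87.3% in chains at 240 min.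

(The numbers in the tables were computed for an exercise; noise was put on by code.)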